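The route rests on disconnecting C2–C3 of ring C. C2 of the flavanone is benzylic to ring B and bonded to O1, so its C–H bond in an aryl benzyl ether is activated toward a carbenoid generated at C3. In a single operation, a chiral dirhodium carboxylate converts an achiral diazomethyl ketone into the chromanone: N2 is lost, C2–C3 forms, ring C closes and the C2 stereocentre is set. The precursor is a 2,6-dioxygenated farnesylphenyl diazomethyl ketone carrying the ring B benzyl group on the future O1 and silyl ethers on all other phenols; it is assembled in five linear steps from phloroacetophenone, and one buffered fluoride treatment then releases the target.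

Key step: step 8

Conventions: flavanone locants (O1, C2, C3, C4, C4a, C5–C8, C8a; ring A = benzo ring, ring B = 2-aryl group, ring C = pyranone ring) are used for 12, 13 and the discussion of step 8. The acetophenones are numbered with the acyl-bearing carbon as C1 and the farnesyl-bearing carbon as C3. Farnesyl = (2E,6E)-3,7,11-trimethyldodeca-2,6,10-trien-1-yl; TBS = tert-butyldimethylsilyl; TIPS = triisopropylsilyl; p-ABSA = 4-acetamidobenzenesulfonyl azide; Rh2(PTTL)4 = dirhodium tetrakis[N-phthaloyl-tert-leucinate], a carboxylate complex of divalent rhodium.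

Assumption: the absolute sense of induction of Rh2(PTTL)4 on this substrate cannot be predicted with certainty. The two enantiomers of the catalyst are equally accessible; the one that delivers the 2S product in a pilot run is to be used.

Step 1
Reactants: 1 2,4,6-trihydroxyacetophenone; 2 (2E,6E)-farnesyl bromide
Product: 3 1-[2,4,6-trihydroxy-3-[(2E,6E)-farnesyl]phenyl]ethanone
Conditions: DBU (1 equiv per 2), THF, 0 °C → rt; 1 in twofold excess
Reagents that add atoms: none
Why: C-alkylation of a phloroglucinol-type phenolate (nuclear prenylation): the delocalised anion of 1 attacks the primary allylic bromide by SN2 at a ring carbon between two oxygens, which avoids allylic transposition and keeps both E alkenes, while the excess of 1 holds back double alkylation.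

Step 2
Reactants: 3 1-[2,4,6-trihydroxy-3-[(2E,6E)-farnesyl]phenyl]ethanone
Product: 4 1-[4-(TBSO)-2,6-dihydroxy-3-[(2E,6E)-farnesyl]phenyl]ethanone
Conditions: TBSCl (1.05 equiv), imidazole, CH2Cl2–DMF, 0 °C
Reagents that add atoms: tert-butyldimethylsilyl chloride, CC(C)(C)[Si](C)(C)Cl
Why: Kinetically controlled phenol silylation: the 4-OH is the only hydroxyl not tied up in a hydrogen bond to the acetyl C=O and is the most acidic, so it should be silylated well ahead of the chelated 2-OH and 6-OH.

Step 3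
Reactants: 5 3,5-dihydroxybenzaldehyde
Product: 6 3,5-bis(TIPSO)benzaldehyde
Conditions: TIPSCl (2.2 equiv), imidazole, DMF, rt
Reagents that add atoms: triisopropylsilyl chloride, CC(C)[Si](Cl)(C(C)C)C(C)C
Why: Imidazole-promoted silylation of both phenols; TIPS is chosen for ring B because these ethers must last through six further steps and their bulk screens the ring B carbons next to the future C2.

Step 4
Reactants: 6 3,5-bis(TIPSO)benzaldehyde
Product: 7 [3,5-bis(TIPSO)phenyl]methanol
Conditions: NaBH4, MeOH–THF, 0 °C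
Reagents that add atoms: none
Why: Borohydride reduction of the aryl aldehyde gives the benzylic alcohol needed as the Mitsunobu partner; aryl TIPS ethers withstand NaBH4 in methanol at 0 °C.

Step 5
Reactants: 4 1-[4-(TBSO)-2,6-dihydroxy-3-[(2E,6E)-farnesyl]phenyl]ethanone; 7 [3,5-bis(TIPSO)phenyl]methanol
Product: 8 1-[6-{[3,5-bis(TIPSO)phenyl]methoxy}-4-(TBSO)-2-hydroxy-3-[(2E,6E)-farnesyl]phenyl]ethanone
Conditions: PPh3, DIAD (added last, slowly), THF, 0 °C → rt
Reagents that add atoms: none
Why: Mitsunobu etherification: the phenoxide displaces the benzylic alkoxyphosphonium ion, and of the two chelated hydroxyls the 6-OH, flanked only by H-5, is less hindered than the 2-OH wedged between the acetyl and farnesyl groups (the same preference that 3-prenylated phloroacetophenones show on O-alkylation), while the remaining 2-OH stays locked in its hydrogen bond and should resist a second etherification.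

Step 6
Reactants: 8 1-[6-{[3,5-bis(TIPSO)phenyl]methoxy}-4-(TBSO)-2-hydroxy-3-[(2E,6E)-farnesyl]phenyl]ethanone
Product: 9 1-[6-{[3,5-bis(TIPSO)phenyl]methoxy}-2,4-bis(TBSO)-3-[(2E,6E)-farnesyl]phenyl]ethanone
Conditions: TBSOTf, 2,6-lutidine, CH2Cl2, −78 → 0 °C
Reagents that add atoms: tert-butyldimethylsilyl trifluoromethanesulfonate, CC(C)(C)[Si](C)(C)OS(=O)(=O)C(F)(F)F
Why: O-silylation with a silyl triflate: the chelated, doubly flanked 2-OH needs the strongly electrophilic TBSOTf, while 2,6-lutidine is too weak and too hindered a base to enolise the methyl ketone at low temperature.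

Step 7
Reactants: 9 1-[6-{[3,5-bis(TIPSO)phenyl]methoxy}-2,4-bis(TBSO)-3-[(2E,6E)-farnesyl]phenyl]ethanone
Product: 11 2-diazo-1-[6-{[3,5-bis(TIPSO)phenyl]methoxy}-2,4-bis(TBSO)-3-[(2E,6E)-farnesyl]phenyl]ethanone, via trifluoroacetyl diketone 10 (not isolated)
Conditions: LiN(SiMe3)2, THF, −78 °C; CF3CO2CH2CF3, −78 °C; 1 M aq. HCl quench, 0 °C; crude 10, p-ABSA, Et3N, H2O (1 equiv), MeCN, rt
Reagents that add atoms: 4-acetamidobenzenesulfonyl azide, CC(=O)Nc1ccc(cc1)S(=O)(=O)N=[N+]=[N-]; 2,2,2-trifluoroethyl trifluoroacetate, FC(F)(F)COC(=O)C(F)(F)F (its trifluoroacetyl group stays in 10 only)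
Why: Regitz-type detrifluoroacetylative diazo transfer: the kinetic lithium enolate of the methyl ketone is C-trifluoroacetylated at −78 °C, where silyl migration from the ortho oxygen should be slow, and the activated diketone 10 takes the two terminal nitrogens of the sulfonyl azide and sheds its trifluoroacetyl group as the N-sulfonyl trifluoroacetamide, leaving silyl ethers and alkenes untouched.

Step 8
Reactants: 11 2-diazo-1-[6-{[3,5-bis(TIPSO)phenyl]methoxy}-2,4-bis(TBSO)-3-[(2E,6E)-farnesyl]phenyl]ethanone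
Product: 12 (2S)-5,7-bis(TBSO)-2-[3,5-bis(TIPSO)phenyl]-6-[(2E,6E)-farnesyl]chroman-4-one
Conditions: Rh2(PTTL)4 (2 mol %, using the enantiomer that gives the 2S product), 4 Å MS, CH2Cl2, 0 °C, slow addition of 11 (final 5 mM)
Reagents that add atoms: none
Why: Rh2(PTTL)4 adds to the diazo carbon of 11, N2 leaves, and the electrophilic carbenoid at C3 inserts into one C2–H bond of the O1–CH2–aryl group through a concerted, asynchronous three-centre transition state with hydride-shift character, forming C2–C3 and releasing the catalyst. The closest known reaction type is the dirhodium-carboxylate-catalysed intramolecular C–H insertion of 2-alkoxyaryl diazomethyl ketones next to the ether oxygen, which gives 2-substituted chroman-4-ones. Ring C closes as a six-membered ring by 1,6-insertion (C3, C4, C4a, C8a, O1, C2); no C–H bond is available for a five-membered closure, because the atom five positions from the carbenoid is O1 itself. The C2 stereocentre is set by the catalyst alone (reagent control on an achiral substrate): the phthalimido/tert-butyl ligand sphere selects one of the two enantiotopic benzylic hydrogens. The step needs C–H insertion to win over oxonium-ylide formation at O1 with [1,2]-benzyl shift, over attack at the C5 silyl ether oxygen and over alkene cyclopropanation; this should be secured because C2–H is activated twice (benzylic and alpha to oxygen), O1 is a weakly basic aryl ether oxygen conjugated with the C4 carbonyl, the bulky TBS group shields the C5 oxygen and offers no C–H bond within reach, the C2''=C3'' alkene sits meta to the carbenoid arm and cannot reach it, and slow addition at high dilution suppresses intermolecular cyclopropanation and carbene dimerisation.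

Step 9
Reactants: 12 (2S)-5,7-bis(TBSO)-2-[3,5-bis(TIPSO)phenyl]-6-[(2E,6E)-farnesyl]chroman-4-one
Product: 13 (2S)-2-(3,5-dihydroxyphenyl)-5,7-dihydroxy-6-[(2E,6E)-farnesyl]chroman-4-one
Conditions: Bu4NF, AcOH (in excess over fluoride), THF, 0 °C
Reagents that add atoms: none
Why: Fluoride-driven cleavage of all four aryl silyl ethers (Si–F bond formation); excess acetic acid keeps the liberated phenols protonated, so base-induced E1cB opening of the O1–C2 bond (racemisation at C2) is avoided, and the medium is far too weakly acidic to cyclise a phenol onto the farnesyl chain.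

Compound list

1 | 2,4,6-trihydroxyacetophenone (phloroacetophenone) | CC(=O)c1c(O)cc(O)cc1O | starting material
2 | (2E,6E)-farnesyl bromide, (2E,6E)-1-bromo-3,7,11-trimethyldodeca-2,6,10-triene | CC(C)=CCC/C(C)=C/CC/C(C)=C/CBr | starting material
3 | 1-[2,4,6-trihydroxy-3-[(2E,6E)-3,7,11-trimethyldodeca-2,6,10-trien-1-yl]phenyl]ethanone | CC(C)=CCC/C(C)=C/CC/C(C)=C/Cc1c(O)cc(O)c(C(C)=O)c1O | intermediate
4 | 1-[4-(tert-butyldimethylsilyloxy)-2,6-dihydroxy-3-[(2E,6E)-farnesyl]phenyl]ethanone | CC(C)=CCC/C(C)=C/CC/C(C)=C/Cc1c(O[Si](C)(C)C(C)(C)C)cc(O)c(C(C)=O)c1O | intermediate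
5 | 3,5-dihydroxybenzaldehyde | O=Cc1cc(O)cc(O)c1 | starting material
6 | 3,5-bis(triisopropylsilyloxy)benzaldehyde | O=Cc1cc(O[Si](C(C)C)(C(C)C)C(C)C)cc(O[Si](C(C)C)(C(C)C)C(C)C)c1 | intermediate
7 | [3,5-bis(triisopropylsilyloxy)phenyl]methanol | OCc1cc(O[Si](C(C)C)(C(C)C)C(C)C)cc(O[Si](C(C)C)(C(C)C)C(C)C)c1 | intermediate
8 | 1-[6-{[3,5-bis(triisopropylsilyloxy)phenyl]methoxy}-4-(tert-butyldimethylsilyloxy)-2-hydroxy-3-[(2E,6E)-farnesyl]phenyl]ethanone (free hydroxyl next to the farnesyl group) | CC(C)=CCC/C(C)=C/CC/C(C)=C/Cc1c(O[Si](C)(C)C(C)(C)C)cc(OCc2cc(O[Si](C(C)C)(C(C)C)C(C)C)cc(O[Si](C(C)C)(C(C)C)C(C)C)c2)c(C(C)=O)c1O | intermediate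
9 | 1-[6-{[3,5-bis(triisopropylsilyloxy)phenyl]methoxy}-2,4-bis(tert-butyldimethylsilyloxy)-3-[(2E,6E)-farnesyl]phenyl]ethanone | CC(C)=CCC/C(C)=C/CC/C(C)=C/Cc1c(O[Si](C)(C)C(C)(C)C)cc(OCc2cc(O[Si](C(C)C)(C(C)C)C(C)C)cc(O[Si](C(C)C)(C(C)C)C(C)C)c2)c(C(C)=O)c1O[Si](C)(C)C(C)(C)C | intermediate
10 | 4,4,4-trifluoro-1-[6-{[3,5-bis(triisopropylsilyloxy)phenyl]methoxy}-2,4-bis(tert-butyldimethylsilyloxy)-3-[(2E,6E)-farnesyl]phenyl]butane-1,3-dione (drawn as the diketo tautomer; not isolated) | CC(C)=CCC/C(C)=C/CC/C(C)=C/Cc1c(O[Si](C)(C)C(C)(C)C)cc(OCc2cc(O[Si](C(C)C)(C(C)C)C(C)C)cc(O[Si](C(C)C)(C(C)C)C(C)C)c2)c(C(=O)CC(=O)C(F)(F)F)c1O[Si](C)(C)C(C)(C)C | intermediate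
11 | 2-diazo-1-[6-{[3,5-bis(triisopropylsilyloxy)phenyl]methoxy}-2,4-bis(tert-butyldimethylsilyloxy)-3-[(2E,6E)-farnesyl]phenyl]ethanone (key-step precursor) | CC(C)=CCC/C(C)=C/CC/C(C)=C/Cc1c(O[Si](C)(C)C(C)(C)C)cc(OCc2cc(O[Si](C(C)C)(C(C)C)C(C)C)cc(O[Si](C(C)C)(C(C)C)C(C)C)c2)c(C(=O)C=[N+]=[N-])c1O[Si](C)(C)C(C)(C)C | intermediate
12 | (2S)-5,7-bis(tert-butyldimethylsilyloxy)-2-[3,5-bis(triisopropylsilyloxy)phenyl]-6-[(2E,6E)-farnesyl]chroman-4-one (key-step product) | CC(C)=CCC/C(C)=C/CC/C(C)=C/Cc1c(O[Si](C)(C)C(C)(C)C)cc2c(c1O[Si](C)(C)C(C)(C)C)C(=O)C[C@@H](c1cc(O[Si](C(C)C)(C(C)C)C(C)C)cc(O[Si](C(C)C)(C(C)C)C(C)C)c1)O2 | intermediate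
13 | (2S)-2-(3,5-dihydroxyphenyl)-5,7-dihydroxy-6-[(2E,6E)-3,7,11-trimethyldodeca-2,6,10-trien-1-yl]chroman-4-one | CC(C)=CCC/C(C)=C/CC/C(C)=C/Cc1c(O)cc2c(c1O)C(=O)C[C@@H](c1cc(O)cc(O)c1)O2 | target

Total step count: 9 (steps 1, 2 and 5–9 on the main line; steps 3 and 4 for the ring B alcohol).
Longest linear sequence: 7 steps (1, 2, 5, 6, 7, 8, 9, starting from 1).

Steps most likely to fail

Step 8. The carbenoid may be intercepted by the lone pair of O1 (oxonium ylide, then [1,2]-benzyl shift) faster than it inserts, or the catalyst may not tell the two enantiotopic benzylic hydrogens apart. The fallback makes O1–C2 instead of C2–C3 and sets out from 4 and 6. Pyrrolidine in MeCN at 50 °C should bring about aldol condensation and oxa-Michael closure through the less hindered chelated hydroxyl, giving racemic 5-hydroxy-7-(tert-butyldimethylsilyloxy)-2-[3,5-bis(triisopropylsilyloxy)phenyl]-6-[(2E,6E)-farnesyl]chroman-4-one F1. Closure through the other chelated hydroxyl is a competing process whose product must be removed by chromatography. Preparative HPLC on a cellulose tris(3,5-dimethylphenylcarbamate) phase should then deliver the (2S)-enantiomer F2. Bu4NF/AcOH as in step 9 removes its three silyl ethers, and the route is rejoined at 13.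

Step 5. Etherification may occur at the wrong chelated hydroxyl (the one beside the farnesyl group) or at both, which would carry the wrong ring A substitution pattern forward. The regiochemistry of 8 is to be checked by an NOE contact between the OCH2 group and H-5 before going on. The fallback forms the ether before the farnesyl group is present, when both chelated hydroxyls are equivalent, and sets out from 1. TBSCl (2.1 equiv) and imidazole in DMF should give 1-[2,4-bis(tert-butyldimethylsilyloxy)-6-hydroxyphenyl]ethanone F3, with one chelated hydroxyl left. Mitsunobu coupling with 7 (PPh3, DIAD, THF) gives 1-[2-{[3,5-bis(triisopropylsilyloxy)phenyl]methoxy}-4,6-bis(tert-butyldimethylsilyloxy)phenyl]ethanone F4 with no regiochemical choice. K2CO3 in MeOH at 0 °C should cleave only the two TBS ethers activated by the ortho/para acetyl group, giving 1-[2-{[3,5-bis(triisopropylsilyloxy)phenyl]methoxy}-4,6-dihydroxyphenyl]ethanone F5. C-farnesylation with 2 and DBU as in step 1, at the ring carbon between the two free hydroxyls and away from the bulky benzyloxy flank, gives 1-[6-{[3,5-bis(triisopropylsilyloxy)phenyl]methoxy}-2,4-dihydroxy-3-[(2E,6E)-farnesyl]phenyl]ethanone F6. TBSOTf (2.5 equiv) and 2,6-lutidine silylate both hydroxyls, and the route is rejoined at 9.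

Step 7. The ortho TBS group may migrate from the phenolic oxygen to the enolate oxygen, or C-trifluoroacetylation of the hindered ketone may stay incomplete. The fallback activates the methyl ketone without an enolate and sets out from 9. Heating with Me2NCH(OMe)2 in toluene at 90 °C should give the enaminone (E)-3-(dimethylamino)-1-[6-{[3,5-bis(triisopropylsilyloxy)phenyl]methoxy}-2,4-bis(tert-butyldimethylsilyloxy)-3-[(2E,6E)-farnesyl]phenyl]prop-2-en-1-one F7 under neutral conditions. p-ABSA in MeCN at rt to 40 °C then adds across the enamine C=C bond, and the triazoline collapses to the diazomethyl ketone and an N-sulfonylformamidine (diazo transfer with C=C cleavage). The route is rejoined at 11.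

Further compounds

F1 | step 8 | racemic 5-hydroxy-7-(tert-butyldimethylsilyloxy)-2-[3,5-bis(triisopropylsilyloxy)phenyl]-6-[(2E,6E)-farnesyl]chroman-4-one | CC(C)=CCC/C(C)=C/CC/C(C)=C/Cc1c(O[Si](C)(C)C(C)(C)C)cc2c(c1O)C(=O)CC(c1cc(O[Si](C(C)C)(C(C)C)C(C)C)cc(O[Si](C(C)C)(C(C)C)C(C)C)c1)O2
F2 | step 8 | (2S)-5-hydroxy-7-(tert-butyldimethylsilyloxy)-2-[3,5-bis(triisopropylsilyloxy)phenyl]-6-[(2E,6E)-farnesyl]chroman-4-one | CC(C)=CCC/C(C)=C/CC/C(C)=C/Cc1c(O[Si](C)(C)C(C)(C)C)cc2c(c1O)C(=O)C[C@@H](c1cc(O[Si](C(C)C)(C(C)C)C(C)C)cc(O[Si](C(C)C)(C(C)C)C(C)C)c1)O2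
F3 | step 5 | 1-[2,4-bis(tert-butyldimethylsilyloxy)-6-hydroxyphenyl]ethanone | CC(=O)c1c(O)cc(O[Si](C)(C)C(C)(C)C)cc1O[Si](C)(C)C(C)(C)C
F4 | step 5 | 1-[2-{[3,5-bis(triisopropylsilyloxy)phenyl]methoxy}-4,6-bis(tert-butyldimethylsilyloxy)phenyl]ethanone | CC(=O)c1c(OCc2cc(O[Si](C(C)C)(C(C)C)C(C)C)cc(O[Si](C(C)C)(C(C)C)C(C)C)c2)cc(O[Si](C)(C)C(C)(C)C)cc1O[Si](C)(C)C(C)(C)C
F5 | step 5 | 1-[2-{[3,5-bis(triisopropylsilyloxy)phenyl]methoxy}-4,6-dihydroxyphenyl]ethanone | CC(=O)c1c(OCc2cc(O[Si](C(C)C)(C(C)C)C(C)C)cc(O[Si](C(C)C)(C(C)C)C(C)C)c2)cc(O)cc1O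
F6 | step 5 | 1-[6-{[3,5-bis(triisopropylsilyloxy)phenyl]methoxy}-2,4-dihydroxy-3-[(2E,6E)-farnesyl]phenyl]ethanone | CC(C)=CCC/C(C)=C/CC/C(C)=C/Cc1c(O)cc(OCc2cc(O[Si](C(C)C)(C(C)C)C(C)C)cc(O[Si](C(C)C)(C(C)C)C(C)C)c2)c(C(C)=O)c1O
F7 | step 7 | (E)-3-(dimethylamino)-1-[6-{[3,5-bis(triisopropylsilyloxy)phenyl]methoxy}-2,4-bis(tert-butyldimethylsilyloxy)-3-[(2E,6E)-farnesyl]phenyl]prop-2-en-1-one | CC(C)=CCC/C(C)=C/CC/C(C)=C/Cc1c(O[Si](C)(C)C(C)(C)C)cc(OCc2cc(O[Si](C(C)C)(C(C)C)C(C)C)cc(O[Si](C(C)C)(C(C)C)C(C)C)c2)c(C(=O)/C=C/N(C)C)c1O[Si](C)(C)C(C)(C)C
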